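Ring B of the 4-hydroxycoumarin (O1–C2(=O)–C3=C4(OH), with the stereogenic C1' on C3) is cut at two bonds in one retrosynthetic move, C3–C1' and C4–C4a. The ring is read as an aryloxycarbonyl ketene that has acylated its own arene; that ketene arises by a Wolff shift of C1' from the future C4 carbonyl carbon to C3. Heating the 3-methoxyphenyl 2-diazo-3-oxo ester of the complete (S,E,Z) side chain should therefore give the target directly, with retention at C1'. The precursor is assembled from a Roche-ester-derived E iodoalkene and a lactone-derived Z alkylzinc, followed by a diazoacetate aldol and oxidation.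

Key step: step 14

Remarks on the chemistry (assumptions):
- Side-chain atoms are primed, C1' being the carbon on C3; the target is 1'S, 2'E, 6'Z, with the ketone at C8'.
- The (R)-hydroxy ester maps onto (S)-C1' because its CH2OH carbon ends as C4 and its ester carbon as C2'; only the CIP priorities change.
- The aryl ester enters together with the diazo group, so the α-stereogenic β,γ-unsaturated acyl unit is never activated as an acid derivative and never meets diazo-transfer base.
- The diazo keto ester goes into the key step unprotected; the remote Z enone is assumed inert to the ketene and to neutral heating at 140 °C.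

Step 1
Reactants: 1 methyl (R)-3-hydroxy-2-methylpropanoate
Product: 2 methyl (R)-3-[(tert-butyldimethylsilyl)oxy]-2-methylpropanoate
Conditions: TBSCl, imidazole, CH2Cl2, 0 °C → rt
Reagents that add atoms: tert-butyldimethylsilyl chloride, CC(C)(C)[Si](C)(C)Cl
Why: Imidazole-promoted O-silylation of a primary alcohol, in which neither the ester nor the stereocentre takes part.

Step 2
Reactants: 2 methyl (R)-3-[(tert-butyldimethylsilyl)oxy]-2-methylpropanoate
Product: 4 (S)-tert-butyldimethyl[(2-methylbut-3-yn-1-yl)oxy]silane, via silyloxy aldehyde 3 (not isolated)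
Conditions: iBu2AlH (DIBAL-H), CH2Cl2, −78 °C; then MeOH, K2CO3, dimethyl (1-diazo-2-oxopropyl)phosphonate, −78 °C → rt
Reagents that add atoms: dimethyl (1-diazo-2-oxopropyl)phosphonate, CC(=O)C(=[N+]=[N-])P(=O)(OC)OC
Why: Partial ester reduction at −78 °C followed in the same flask by Seyferth–Gilbert homologation with the Ohira–Bestmann reagent turns the ester carbon into an alkyne carbon while the epimerisable α-methyl aldehyde 3 is never isolated; the descriptor changes from R to S by priority only.

Step 3
Reactants: 4 (S)-tert-butyldimethyl[(2-methylbut-3-yn-1-yl)oxy]silane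
Product: 6 (S,E)-tert-butyl[(4-iodo-2,3-dimethylbut-3-en-1-yl)oxy]dimethylsilane, via alkenyl(dimethyl)alane 5 (not isolated)
Conditions: AlMe3, Cp2ZrCl2 (cat.), CH2Cl2, 0 °C → rt; then I2, THF, −30 → 0 °C
Reagents that add atoms: trimethylaluminium, C[Al](C)C; iodine, II
Why: Cp2ZrCl2-catalysed Negishi carboalumination adds methyl and aluminium syn across the terminal alkyne with aluminium at the terminal carbon, and iodinolysis of the C–Al bond with retention fixes the E iodoalkene; the stereocentre is a bystander.

Step 4
Reactants: 7 4-methyl-5,6-dihydro-2H-pyran-2-one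
Product: 8 (Z)-5-hydroxy-N-methoxy-N,3-dimethylpent-2-enamide
Conditions: MeNH(OMe)·HCl, AlMe3, CH2Cl2, 0 °C → rt; aqueous potassium sodium tartrate work-up
Reagents that add atoms: N,O-dimethylhydroxylamine hydrochloride, CNOC.Cl
Why: Aluminium-amide aminolysis of a lactone (Weinreb amide formation) leaves the C=C bond untouched, so the cis relation of carbonyl and CH2 chain enforced by the ring is delivered as the Z alkene.

Step 5
Reactants: 8 (Z)-5-hydroxy-N-methoxy-N,3-dimethylpent-2-enamide
Product: 9 (Z)-5-iodo-N-methoxy-N,3-dimethylpent-2-enamide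
Conditions: I2, PPh3, imidazole, CH2Cl2, 0 °C
Reagents that add atoms: iodine, II
Why: Appel-type iodination of a primary alcohol under non-acidic conditions, which forestalls relactonisation of the cis hydroxy amide; 9 is used without storage.

Step 6
Reactants: 9 (Z)-5-iodo-N-methoxy-N,3-dimethylpent-2-enamide; 6 (S,E)-tert-butyl[(4-iodo-2,3-dimethylbut-3-en-1-yl)oxy]dimethylsilane
Product: 11 (2Z,6E,8S)-9-[(tert-butyldimethylsilyl)oxy]-N-methoxy-N,3,7,8-tetramethylnona-2,6-dienamide, via alkylzinc iodide 10 (not isolated)
Conditions: Zn dust (activated with BrCH2CH2Br and Me3SiCl), LiCl, THF, 30 °C; then 6, Pd(OAc)2 (cat.), SPhos (2-dicyclohexylphosphino-2',6'-dimethoxybiphenyl), THF, rt → 40 °C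
Reagents that add atoms: none
Why: LiCl-assisted zinc insertion into a primary alkyl iodide gives an alkylzinc that tolerates the N-methoxy-N-methyl amide, and palladium-catalysed sp3–sp2 Negishi coupling joins C4' to C3' with retention of the E geometry, the bulky biarylphosphine favouring reductive elimination over β-hydride elimination.

Step 7
Reactants: 11 (2Z,6E,8S)-9-[(tert-butyldimethylsilyl)oxy]-N-methoxy-N,3,7,8-tetramethylnona-2,6-dienamide; 12 isobutylmagnesium bromide
Product: 13 (5Z,9E,11S)-12-[(tert-butyldimethylsilyl)oxy]-2,6,10,11-tetramethyldodeca-5,9-dien-4-one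
Conditions: THF, −78 → 0 °C; aq. NH4Cl
Reagents that add atoms: none
Why: Weinreb ketone synthesis, in which the N-methoxy-N-methyl amide accepts a single equivalent of Grignard reagent and releases the ketone only on work-up; the β,β-disubstituted Z alkene is too hindered for conjugate addition and keeps its geometry.

Step 8
Reactants: 13 (5Z,9E,11S)-12-[(tert-butyldimethylsilyl)oxy]-2,6,10,11-tetramethyldodeca-5,9-dien-4-one
Product: 14 (5Z,9E,11S)-12-hydroxy-2,6,10,11-tetramethyldodeca-5,9-dien-4-one
Conditions: HF·pyridine, pyridine, THF, 0 °C → rt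
Reagents that add atoms: none
Why: Buffered fluoride desilylation of a primary TBS ether under nearly neutral conditions, chosen over more basic fluoride sources so that the Z enone is neither enolised nor isomerised.

Step 9
Reactants: 14 (5Z,9E,11S)-12-hydroxy-2,6,10,11-tetramethyldodeca-5,9-dien-4-one
Product: 15 (2S,3E,7Z)-2,3,7,11-tetramethyl-9-oxododeca-3,7-dienal
Conditions: Dess–Martin periodinane, NaHCO3, CH2Cl2, 0 °C → rt
Reagents that add atoms: none
Why: Buffered Dess–Martin oxidation is the standard non-epimerising access to α-stereogenic β,γ-unsaturated aldehydes; 15 is used crude and at once.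

Step 10
Reactants: 16 3-methoxyphenol; 17 bromoacetyl bromide
Product: 18 3-methoxyphenyl bromoacetate
Conditions: pyridine, CH2Cl2, 0 °C
Reagents that add atoms: none
Why: O-acylation of a phenol by an acyl bromide with pyridine as acid acceptor.

Step 11
Reactants: 18 3-methoxyphenyl bromoacetate
Product: 20 3-methoxyphenyl diazoacetate, via N-alkyl ditosylhydrazide 19 (not isolated)
Conditions: TsNHNHTs, DBU, THF, 0 °C
Reagents that add atoms: N,N'-ditosylhydrazine, Cc1ccc(cc1)S(=O)(=O)NNS(=O)(=O)c1ccc(C)cc1
Why: Diazoacetate synthesis from a bromoacetate and N,N'-ditosylhydrazine, in which N-alkylation to 19 and base-induced loss of two sulfinates unveil the diazo group within minutes at 0 °C, a window the aryl ester should survive.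

Step 12
Reactants: 20 3-methoxyphenyl diazoacetate; 15 (2S,3E,7Z)-2,3,7,11-tetramethyl-9-oxododeca-3,7-dienal
Product: 22 3-methoxyphenyl (4S,5E,9Z)-2-diazo-3-hydroxy-4,5,9,13-tetramethyl-11-oxotetradeca-5,9-dienoate, via lithiated diazoacetate 21 (not isolated)
Conditions: LiN(SiMe3)2, THF, −78 °C, 5 min; then 15, −78 °C; AcOH, −78 °C
Reagents that add atoms: none
Why: Aldol-type addition of a lithiated diazoacetate to an aldehyde, which at −78 °C should be far faster at the aldehyde than at the conjugated ketone and faster than α-deprotonation, so C4 stays S; the new carbinol centre C3 forms as a mixture and is erased in step 13.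

Step 13
Reactants: 22 3-methoxyphenyl (4S,5E,9Z)-2-diazo-3-hydroxy-4,5,9,13-tetramethyl-11-oxotetradeca-5,9-dienoate
Product: 23 3-methoxyphenyl (4S,5E,9Z)-2-diazo-4,5,9,13-tetramethyl-3,11-dioxotetradeca-5,9-dienoate
Conditions: Dess–Martin periodinane, NaHCO3, CH2Cl2, 0 °C → rt
Reagents that add atoms: none
Why: Dess–Martin oxidation of an α-diazo-β-hydroxy ester to the 2-diazo-3-oxo ester, a mild non-basic oxidation that leaves the diazo group, the aryl ester and the enolisable allylic C4 stereocentre untouched.

Step 14
Reactants: 23 3-methoxyphenyl (4S,5E,9Z)-2-diazo-4,5,9,13-tetramethyl-3,11-dioxotetradeca-5,9-dienoate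
Product: 25 4-hydroxy-7-methoxy-3-[(2S,3E,7Z)-3,7,11-trimethyl-9-oxododeca-3,7-dien-2-yl]-2H-chromen-2-one, via aryloxycarbonyl ketene 24 (not isolated)
Conditions: o-xylene (dry, degassed), 140 °C, syringe-pump addition to 0.003 M, Ar, dark; SiO2 chromatography
Reagents that add atoms: none
Why: Proposed new method: heating should expel N2 from 23 in concert with a 1,2-shift of C1' from the ketone carbon to the diazo carbon (thermal Wolff rearrangement, known for 2-diazo-3-oxo esters, with retention at the migrating carbon) to give ketene 24, whose digonal carbon is then attacked by the arene carbon ortho to the ester oxygen and para to methoxy, the closest precedent being the thermal closure of aryl malonate-derived ketenes to 4-hydroxycoumarins; the novelty is the tandem on an aryl ester. Ring B closes in a six-membered mode at the digonal ketene carbon, exo with respect to the C4=O π bond that is consumed (6-exo-dig) while the surviving C3=C4 bond lies inside the ring, and a proton shift then restores the arene and leaves the 4-hydroxy enol. No stereocentre is created; the S centre C1' is only transferred, its configuration being held by the concerted suprafacial shift and by a neutral aprotic medium that cannot enolise it. Three selectivities are needed: migration of C1' rather than aryloxy (the usual preference of diazo keto esters, the acyl group lying s-Z so that C1' is anti to the departing N2), closure para rather than ortho to methoxy (stronger activation and less crowding, any 5-methoxy isomer being removed by chromatography), and ring closure rather than ketene dimerisation or O-acylation of the product (high dilution in a dry inert solvent). The absence of metals shuts off the carbenoid paths of β,γ-unsaturated diazo ketones (cyclopropanation, vinylogous Wolff), and 140 °C without acid, base or light should leave the Z enone in place.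

Compound list
1 | methyl (R)-3-hydroxy-2-methylpropanoate | OC[C@@H](C)C(=O)OC | starting material
2 | methyl (R)-3-[(tert-butyldimethylsilyl)oxy]-2-methylpropanoate | CC(C)(C)[Si](C)(C)OC[C@@H](C)C(=O)OC | intermediate
3 | (R)-3-[(tert-butyldimethylsilyl)oxy]-2-methylpropanal | CC(C)(C)[Si](C)(C)OC[C@@H](C)C=O | intermediate (not isolated)
4 | (S)-tert-butyldimethyl[(2-methylbut-3-yn-1-yl)oxy]silane | CC(C)(C)[Si](C)(C)OC[C@@H](C)C#C | intermediate
5 | [(1E,3S)-4-[(tert-butyldimethylsilyl)oxy]-2,3-dimethylbut-1-en-1-yl]dimethylalane | CC(C)(C)[Si](C)(C)OC[C@@H](C)/C(C)=C/[Al](C)C | intermediate (not isolated)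
6 | (S,E)-tert-butyl[(4-iodo-2,3-dimethylbut-3-en-1-yl)oxy]dimethylsilane | CC(C)(C)[Si](C)(C)OC[C@@H](C)/C(C)=C/I | intermediate
7 | 4-methyl-5,6-dihydro-2H-pyran-2-one | CC1=CC(=O)OCC1 | starting material
8 | (Z)-5-hydroxy-N-methoxy-N,3-dimethylpent-2-enamide | OCC/C(C)=C\C(=O)N(C)OC | intermediate
9 | (Z)-5-iodo-N-methoxy-N,3-dimethylpent-2-enamide | ICC/C(C)=C\C(=O)N(C)OC | intermediate
10 | [(3Z)-5-[methoxy(methyl)amino]-3-methyl-5-oxopent-3-en-1-yl]zinc iodide | I[Zn]CC/C(C)=C\C(=O)N(C)OC | intermediate (not isolated)
11 | (2Z,6E,8S)-9-[(tert-butyldimethylsilyl)oxy]-N-methoxy-N,3,7,8-tetramethylnona-2,6-dienamide | CC(C)(C)[Si](C)(C)OC[C@@H](C)/C(C)=C/CC/C(C)=C\C(=O)N(C)OC | intermediate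
12 | isobutylmagnesium bromide | CC(C)C[Mg]Br | starting material
13 | (5Z,9E,11S)-12-[(tert-butyldimethylsilyl)oxy]-2,6,10,11-tetramethyldodeca-5,9-dien-4-one | CC(C)(C)[Si](C)(C)OC[C@@H](C)/C(C)=C/CC/C(C)=C\C(=O)CC(C)C | intermediate
14 | (5Z,9E,11S)-12-hydroxy-2,6,10,11-tetramethyldodeca-5,9-dien-4-one | OC[C@@H](C)/C(C)=C/CC/C(C)=C\C(=O)CC(C)C | intermediate
15 | (2S,3E,7Z)-2,3,7,11-tetramethyl-9-oxododeca-3,7-dienal | O=C[C@@H](C)/C(C)=C/CC/C(C)=C\C(=O)CC(C)C | intermediate
16 | 3-methoxyphenol | COc1cccc(O)c1 | starting material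
17 | bromoacetyl bromide | BrCC(Br)=O | starting material
18 | 3-methoxyphenyl bromoacetate | COc1cccc(OC(=O)CBr)c1 | intermediate
19 | 3-methoxyphenyl 2-[1,2-bis(4-methylbenzenesulfonyl)hydrazin-1-yl]acetate | COc1cccc(OC(=O)CN(NS(=O)(=O)c2ccc(C)cc2)S(=O)(=O)c2ccc(C)cc2)c1 | intermediate (not isolated)
20 | 3-methoxyphenyl diazoacetate | COc1cccc(OC(=O)C=[N+]=[N-])c1 | intermediate
21 | 3-methoxyphenyl diazo(lithio)acetate | COc1cccc(OC(=O)C([Li])=[N+]=[N-])c1 | intermediate (not isolated)
22 | 3-methoxyphenyl (4S,5E,9Z)-2-diazo-3-hydroxy-4,5,9,13-tetramethyl-11-oxotetradeca-5,9-dienoate (C3 epimer mixture) | COc1cccc(OC(=O)C(=[N+]=[N-])C(O)[C@@H](C)/C(C)=C/CC/C(C)=C\C(=O)CC(C)C)c1 | intermediate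
23 | 3-methoxyphenyl (4S,5E,9Z)-2-diazo-4,5,9,13-tetramethyl-3,11-dioxotetradeca-5,9-dienoate | COc1cccc(OC(=O)C(=[N+]=[N-])C(=O)[C@@H](C)/C(C)=C/CC/C(C)=C\C(=O)CC(C)C)c1 | intermediate
24 | 3-methoxyphenyl (3S,4E,8Z)-3,4,8,12-tetramethyl-10-oxo-2-(oxomethylidene)trideca-4,8-dienoate | COc1cccc(OC(=O)C(=C=O)[C@@H](C)/C(C)=C/CC/C(C)=C\C(=O)CC(C)C)c1 | intermediate (not isolated)
25 | 4-hydroxy-7-methoxy-3-[(2S,3E,7Z)-3,7,11-trimethyl-9-oxododeca-3,7-dien-2-yl]-2H-chromen-2-one | COc1ccc2c(O)c([C@@H](C)/C(C)=C/CC/C(C)=C\C(=O)CC(C)C)c(=O)oc2c1 | target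

Total step count: 14. Longest linear sequence: 10 steps (steps 1, 2, 3, 6, 7, 8, 9, 12, 13, 14).

Steps most likely to fail

Step 14 (key step). The ketene may be lost to dimerisation or to O-acylation of the product enol before the arene attacks. Closure may also demand a temperature at which the Z enone isomerises by a 1,5-hydrogen shift, or at which the 4-hydroxyl adds to the C2'=C3' alkene. The fallback builds ring B by known chemistry in a different way and sets out from aldehyde 15.
- Pinnick oxidation (NaClO2, NaH2PO4, 2-methyl-2-butene, t-BuOH/H2O) would give (2S,3E,7Z)-2,3,7,11-tetramethyl-9-oxododeca-3,7-dienoic acid F1.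
- Isobutyl chloroformate and N-methylmorpholine at −15 °C would give (2S,3E,7Z)-2,3,7,11-tetramethyl-9-oxododeca-3,7-dienoic 2-methylpropyl carbonic anhydride F2.
- Me3SiCHN2 would convert it to (3S,4E,8Z)-1-diazo-3,4,8,12-tetramethyltrideca-4,8-diene-2,10-dione F3.
- Arndt–Eistert-type Wolff rearrangement (AgO2CPh, Et3N, THF, dark; retention at the migrating carbon) in the presence of methyl 2-hydroxy-4-methoxybenzoate would give methyl 4-methoxy-2-{[(3R,4E,8Z)-3,4,8,12-tetramethyl-10-oxotrideca-4,8-dienoyl]oxy}benzoate F4.
- Dieckmann-type closure (LiN(SiMe3)2, THF, −78 → 0 °C), in which the ester enolate attacks the neighbouring methyl ester, would form the C3–C4 bond and come back to the route at target 25.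

Step 12. Acyl transfer or self-condensation of the lithiated aryl ester, addition to the conjugated ketone, or retro-aldol cleavage during the quench may erode the aldol. The fallback sets out from 15 and 20: a tin-dichloride-catalysed Roskamp reaction (SnCl2, CH2Cl2, rt; loss of N2 and 1,2-hydride shift without base) would give 3-methoxyphenyl (4S,5E,9Z)-4,5,9,13-tetramethyl-3,11-dioxotetradeca-5,9-dienoate F5. Regitz diazo transfer (4-acetamidobenzenesulfonyl azide, Et3N, MeCN, 0 °C) would then return to the route at 23.

Step 6. Zinc insertion may be sluggish, the alkylzinc may be protonated or captured by the cis amide, or β-hydride elimination after transmetalation may give a dienamide. The fallback sets out from 6 and 9: a nickel-catalysed reductive cross-electrophile coupling (NiBr2·DME, 4,4'-di-tert-butyl-2,2'-bipyridine, Mn powder, NaI, DMA, rt) would engage the alkyl iodide as a radical, so no organometallic reagent has to be made. It forms no new compound (F0) and comes back to the route at 11.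

Further compounds
F1 | step 14 | (2S,3E,7Z)-2,3,7,11-tetramethyl-9-oxododeca-3,7-dienoic acid | O=C(O)[C@@H](C)/C(C)=C/CC/C(C)=C\C(=O)CC(C)C
F2 | step 14 | (2S,3E,7Z)-2,3,7,11-tetramethyl-9-oxododeca-3,7-dienoic 2-methylpropyl carbonic anhydride | CC(C)COC(=O)OC(=O)[C@@H](C)/C(C)=C/CC/C(C)=C\C(=O)CC(C)C
F3 | step 14 | (3S,4E,8Z)-1-diazo-3,4,8,12-tetramethyltrideca-4,8-diene-2,10-dione | [N-]=[N+]=CC(=O)[C@@H](C)/C(C)=C/CC/C(C)=C\C(=O)CC(C)C
F4 | step 14 | methyl 4-methoxy-2-{[(3R,4E,8Z)-3,4,8,12-tetramethyl-10-oxotrideca-4,8-dienoyl]oxy}benzoate | COC(=O)c1ccc(OC)cc1OC(=O)C[C@@H](C)/C(C)=C/CC/C(C)=C\C(=O)CC(C)C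
F5 | step 12 | 3-methoxyphenyl (4S,5E,9Z)-4,5,9,13-tetramethyl-3,11-dioxotetradeca-5,9-dienoate | COc1cccc(OC(=O)CC(=O)[C@@H](C)/C(C)=C/CC/C(C)=C\C(=O)CC(C)C)c1
F0 | step 6 | none | none
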